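**Retrosynthetic overview**
- The palmitate C–O bond is cut first: the ester comes from caesium palmitate and a benzylic chloride, itself unmasked from a benzylic NMe2 group.
- The diaryl ether C–O bond is cut next: Ullmann coupling of a 2,6-disubstituted ring-A phenol with a ring-B aryl bromide.
- The key C–C bond is Ar–CH2: an intermolecular phenol Mannich reaction joins 4-methoxy-2-(methoxymethoxy)phenol to the formaldehyde/dimethylamine iminium fragment, ortho to the free OH.
- The ring-A phenol comes from 2-hydroxy-4-methoxybenzaldehyde by MOM protection and Baeyer–Villiger oxidation.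
- No ring is formed: both benzene rings are bought intact. The order is C–C bond (Mannich), then Ar–O–Ar, then ester, then removal of the two MOM groups.

Assumption: the target has no stereocentre, so "single enantiomer" is taken as the achiral compound as drawn and no stereocontrol is needed.

**Step 1**
Reactants: 1 2-hydroxy-4-methoxybenzaldehyde
Product: 2 4-methoxy-2-(methoxymethoxy)benzaldehyde
Conditions: MOMCl (1.5 equiv), i-Pr2NEt (2 equiv), CH2Cl2, 0 °C → rt
Reagents that add atoms: chloromethyl methyl ether (MOMCl), COCCl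
Why: Williamson-type O-alkylation (MOM protection) of the phenol masks the future free 3-OH with a group that survives peracid, amine/formaldehyde, hot phosphate base and carboxylate alkylation.

**Step 2**
Reactants: 2 4-methoxy-2-(methoxymethoxy)benzaldehyde
Product: 4 4-methoxy-2-(methoxymethoxy)phenol, via aryl formate 3 (not isolated)
Conditions: mCPBA (1.3 equiv), CH2Cl2, 0 °C → rt; aq. Na2S2O3/NaHCO3 wash; then K2CO3 (cat.), MeOH, rt
Reagents that add atoms: meta-chloroperoxybenzoic acid (mCPBA), OOC(=O)c1cccc(Cl)c1
Why: Baeyer–Villiger (Dakin-type) oxidation, in which the electron-rich 2,4-dialkoxyaryl group migrates in preference to H to give the aryl formate, which base-catalysed methanolysis converts to the phenol.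

**Step 3 (key C–C bond)**
Reactants: 4 4-methoxy-2-(methoxymethoxy)phenol
Product: 5 2-[(dimethylamino)methyl]-4-methoxy-6-(methoxymethoxy)phenol
Conditions: 37% aq. CH2O (1.2 equiv), 40% aq. Me2NH (1.5 equiv), EtOH, rt → 70 °C, N2
Reagents that add atoms: formaldehyde, C=O; dimethylamine, CNC
Why: Intermolecular phenol Mannich reaction, in which the iminium ion formed in situ attacks the only free position ortho to the phenol OH (para is blocked by OMe), forming the Ar–CH2 bond of the target without creating a stereocentre.

**Step 4**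
Reactants: 6 3-bromo-5-methylphenol
Product: 7 1-bromo-3-(methoxymethoxy)-5-methylbenzene
Conditions: MOMCl (1.3 equiv), i-Pr2NEt (1.5 equiv), CH2Cl2, 0 °C → rt
Reagents that add atoms: chloromethyl methyl ether (MOMCl), COCCl
Why: Williamson-type MOM protection of the ring-B phenol, so that only the ring-A phenol can act as nucleophile in the ether coupling.

**Step 5**
Reactants: 5 2-[(dimethylamino)methyl]-4-methoxy-6-(methoxymethoxy)phenol; 7 1-bromo-3-(methoxymethoxy)-5-methylbenzene (1.3 equiv)
Product: 8 1-[5-methoxy-3-(methoxymethoxy)-2-[3-(methoxymethoxy)-5-methylphenoxy]phenyl]-N,N-dimethylmethanamine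
Conditions: CuI (20 mol%), picolinic acid (40 mol%), K3PO4 (2 equiv), DMSO, 90–100 °C, N2
Reagents that add atoms: none
Why: Ullmann diaryl ether synthesis under Cu(I)/picolinic acid catalysis, a system suited to 2,6-disubstituted electron-rich phenols with an unhindered aryl bromide, with the MOM ethers and the tertiary amine inert to phosphate base.

**Step 6**
Reactants: 8 1-[5-methoxy-3-(methoxymethoxy)-2-[3-(methoxymethoxy)-5-methylphenoxy]phenyl]-N,N-dimethylmethanamine
Product: 9 1-(chloromethyl)-5-methoxy-3-(methoxymethoxy)-2-[3-(methoxymethoxy)-5-methylphenoxy]benzene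
Conditions: ClCO2Et (1.3 equiv), CH2Cl2, 0 °C → rt
Reagents that add atoms: ethyl chloroformate, CCOC(=O)Cl
Why: Von Braun-type chloroformate dealkylation, in which N-acylation gives an acylammonium chloride whose chloride cleaves the benzylic C–N bond (benzyl far faster than methyl) to give the benzyl chloride and a neutral carbamate.

**Step 7**
Reactants: 9 1-(chloromethyl)-5-methoxy-3-(methoxymethoxy)-2-[3-(methoxymethoxy)-5-methylphenoxy]benzene; 10 hexadecanoic acid (palmitic acid, 1.2 equiv)
Product: 11 [5-methoxy-3-(methoxymethoxy)-2-[3-(methoxymethoxy)-5-methylphenoxy]phenyl]methyl hexadecanoate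
Conditions: Cs2CO3 (1.5 equiv), Bu4NI (10 mol%), DMF, 50 °C
Reagents that add atoms: none
Why: SN2 O-alkylation of caesium palmitate by the primary benzylic chloride (iodide-catalysed) forms the ester under mild basic conditions that leave the MOM ethers untouched.

**Step 8**
Reactants: 11 [5-methoxy-3-(methoxymethoxy)-2-[3-(methoxymethoxy)-5-methylphenoxy]phenyl]methyl hexadecanoate
Product: 12 Betaethrin H, [3-hydroxy-2-(3-hydroxy-5-methylphenoxy)-5-methoxyphenyl]methyl hexadecanoate
Conditions: ZnBr2 (2 equiv), n-PrSH (4 equiv), CH2Cl2, 0 °C → rt, 15–30 min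
Reagents that add atoms: none
Why: Lewis acid/thiol acetal cleavage of both aryl MOM ethers, with the thiol trapping the methoxymethyl cation so it cannot alkylate the electron-rich rings, under conditions too mild to ionise the benzylic ester or cleave the aryl methyl or diaryl ether.

**Compound list**
1 | 2-hydroxy-4-methoxybenzaldehyde | COc1ccc(C=O)c(O)c1 | starting material
2 | 4-methoxy-2-(methoxymethoxy)benzaldehyde | COCOc1cc(OC)ccc1C=O | intermediate
3 | 4-methoxy-2-(methoxymethoxy)phenyl formate (not isolated) | COCOc1cc(OC)ccc1OC=O | intermediate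
4 | 4-methoxy-2-(methoxymethoxy)phenol | COCOc1cc(OC)ccc1O | intermediate
5 | 2-[(dimethylamino)methyl]-4-methoxy-6-(methoxymethoxy)phenol | CN(C)Cc1cc(OC)cc(OCOC)c1O | intermediate
6 | 3-bromo-5-methylphenol | Cc1cc(O)cc(Br)c1 | starting material
7 | 1-bromo-3-(methoxymethoxy)-5-methylbenzene | COCOc1cc(C)cc(Br)c1 | intermediate
8 | 1-[5-methoxy-3-(methoxymethoxy)-2-[3-(methoxymethoxy)-5-methylphenoxy]phenyl]-N,N-dimethylmethanamine | CN(C)Cc1cc(OC)cc(OCOC)c1Oc1cc(C)cc(OCOC)c1 | intermediate
9 | 1-(chloromethyl)-5-methoxy-3-(methoxymethoxy)-2-[3-(methoxymethoxy)-5-methylphenoxy]benzene | ClCc1cc(OC)cc(OCOC)c1Oc1cc(C)cc(OCOC)c1 | intermediate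
10 | hexadecanoic acid (palmitic acid) | CCCCCCCCCCCCCCCC(=O)O | starting material
11 | [5-methoxy-3-(methoxymethoxy)-2-[3-(methoxymethoxy)-5-methylphenoxy]phenyl]methyl hexadecanoate | CCCCCCCCCCCCCCCC(=O)OCc1cc(OC)cc(OCOC)c1Oc1cc(C)cc(OCOC)c1 | intermediate
12 | Betaethrin H, [3-hydroxy-2-(3-hydroxy-5-methylphenoxy)-5-methoxyphenyl]methyl hexadecanoate (achiral) | CCCCCCCCCCCCCCCC(=O)OCc1cc(OC)cc(O)c1Oc1cc(C)cc(O)c1 | target

**Totals**
Total step count: 8.
Longest linear sequence: 7 steps (steps 1, 2, 3, 5, 6, 7, 8); step 4 is a one-step side branch.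

**Three steps most likely to fail, with fallbacks**

Step 3 (Mannich). Some aminomethylation could occur at the position activated by the two alkoxy groups instead of ortho to OH, or the reaction could be sluggish. The fallback sets out from 4 and comes back at 5. Magnesium-phenoxide-directed ortho-formylation of 4 (MgCl2, Et3N, paraformaldehyde, MeCN, reflux) is an aldol-type addition of the Mg phenoxide to formaldehyde followed by hydride transfer, and it occurs only ortho to OH. It gives 2-hydroxy-5-methoxy-3-(methoxymethoxy)benzaldehyde F1. Reductive amination of this aldehyde (Me2NH, NaBH(OAc)3, 1,2-dichloroethane, rt) then delivers Mannich base 5.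

Step 5 (Ullmann coupling), the riskiest step. The phenol is flanked by OMOM and by a CH2NMe2 group that can chelate copper. The fallback sets out from 5 and comes back at 8, building ring B's oxygen pattern from a cyclohexenone instead of an aryl halide. Commercial 5-methylcyclohexane-1,3-dione is converted with (COCl)2/cat. DMF (CH2Cl2, 0 °C → rt) into racemic 3-chloro-5-methylcyclohex-2-en-1-one F2. Phenol 5 adds to it by addition–elimination (K2CO3, DMF, 60 °C), which tolerates hindered phenoxides, to give the vinylogous ester 3-[2-[(dimethylamino)methyl]-4-methoxy-6-(methoxymethoxy)phenoxy]-5-methylcyclohex-2-en-1-one F3. Kinetic α′-deprotonation and selenenylation (LDA, THF, −78 °C; PhSeCl) gives 3-[2-[(dimethylamino)methyl]-4-methoxy-6-(methoxymethoxy)phenoxy]-5-methyl-6-(phenylselanyl)cyclohex-2-en-1-one F4. Selenoxide elimination (H2O2, pyridine, CH2Cl2, 0 °C) and tautomerisation of the resulting dienone aromatise the ring to 3-[2-[(dimethylamino)methyl]-4-methoxy-6-(methoxymethoxy)phenoxy]-5-methylphenol F5. O-Alkylation (NaH, then 1.05 equiv MOMCl, THF, 0 °C) gives 8.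

Step 8 (MOM removal beside the benzylic ester). The Lewis acid could ionise the ortho-aryloxybenzyl ester, or the MOM cleavage could stall. The fallback sets out from 9 and comes back at 12, installing the ester last. Chloride 9 is displaced with KOAc (DMF, 60 °C) to give [5-methoxy-3-(methoxymethoxy)-2-[3-(methoxymethoxy)-5-methylphenoxy]phenyl]methyl acetate F6. Methanolic HCl (AcCl in MeOH, 40 °C) removes both MOM groups and the acetate, with no sensitive ester present, to give 3-(hydroxymethyl)-2-(3-hydroxy-5-methylphenoxy)-5-methoxyphenol F7. Immobilised Candida antarctica lipase B (Novozym 435) with vinyl palmitate (MTBE/THF, 45 °C) then acylates only the primary benzylic hydroxyl, leaving both phenols free, to give 12.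

**Further compounds**
F1 | step 3 | 2-hydroxy-5-methoxy-3-(methoxymethoxy)benzaldehyde | COCOc1cc(OC)cc(C=O)c1O
F2 | step 5 | 3-chloro-5-methylcyclohex-2-en-1-one (racemic) | CC1CC(Cl)=CC(=O)C1
F3 | step 5 | 3-[2-[(dimethylamino)methyl]-4-methoxy-6-(methoxymethoxy)phenoxy]-5-methylcyclohex-2-en-1-one (racemic) | CC1CC(=O)C=C(Oc2c(CN(C)C)cc(OC)cc2OCOC)C1
F4 | step 5 | 3-[2-[(dimethylamino)methyl]-4-methoxy-6-(methoxymethoxy)phenoxy]-5-methyl-6-(phenylselanyl)cyclohex-2-en-1-one (racemic, diastereomer mixture) | CC1CC(Oc2c(CN(C)C)cc(OC)cc2OCOC)=CC(=O)C1[Se]c1ccccc1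
F5 | step 5 | 3-[2-[(dimethylamino)methyl]-4-methoxy-6-(methoxymethoxy)phenoxy]-5-methylphenol | CN(C)Cc1cc(OC)cc(OCOC)c1Oc1cc(C)cc(O)c1
F6 | step 8 | [5-methoxy-3-(methoxymethoxy)-2-[3-(methoxymethoxy)-5-methylphenoxy]phenyl]methyl acetate | CC(=O)OCc1cc(OC)cc(OCOC)c1Oc1cc(C)cc(OCOC)c1
F7 | step 8 | 3-(hydroxymethyl)-2-(3-hydroxy-5-methylphenoxy)-5-methoxyphenol | OCc1cc(OC)cc(O)c1Oc1cc(C)cc(O)c1
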